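**Strategy.** The target is cut at C3–C3'' into two flavone halves: a 3,3''-biflavone is hydrogenated by one chiral catalyst, syn at both tetrasubstituted C2=C3 bonds, which sets all four stereocentres (2,3-cis twice, C2-symmetric core). Unit A is commercial acacetin. The pyranone ring of unit B is never cyclised; the key step exploits that its C3'' lies between aryl-bearing C2'' and carbonyl C4'', the C2/C3 pair of a 3-oxybenzofuran. Dibromocarbene inserts into that bond of an aromatic 2-aryl-3-silyloxybenzofuran: the furan ring expands to the chromone and the new C3'' arrives with the bromine used to join the halves.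

Key step: step 3

Remark: unprimed locants denote unit A (5,7-dihydroxy half), doubly primed locants unit B (5-hydroxy-7-methoxy half); the ligand enantiomer in step 5 is to be the one expected to give 13 by analogy with simple flavones, and its antipode would be taken if the sense of induction proved opposite.

Step 1
Reactants: 1 acacetin (5,7-dihydroxy-2-(4-methoxyphenyl)-4H-chromen-4-one)
Product: 2 5,7-bis(benzyloxy)-2-(4-methoxyphenyl)-4H-chromen-4-one
Conditions: BnBr (2.5 equiv), K2CO3, DMF, 80 °C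
Reagents that add atoms: benzyl bromide, BrCc1ccccc1
Why: Williamson etherification; heating in DMF should alkylate the chelated 5-OH as well as the 7-OH, which removes the acidic protons before the later lithiation.

Step 2
Reactants: 3 4,6-dimethoxybenzofuran-3(2H)-one; 4 4-bromoanisole
Product: 6 tert-butyl{[4,6-dimethoxy-2-(4-methoxyphenyl)-1-benzofuran-3-yl]oxy}dimethylsilane, via sodium enolate 5 (not isolated)
Conditions: Pd(OAc)2 (2 mol%), XPhos (4 mol%), NaOtBu (2.2 equiv), toluene, 80 °C, Ar; then TBSCl (1.3 equiv), 0 °C → rt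
Reagents that add atoms: tert-butyldimethylsilyl chloride, CC(C)(C)[Si](C)(C)Cl
Why: Pd-catalysed α-arylation of a ketone enolate should arylate the aromatic 3-oxidobenzofuran at C2, and the more acidic product stays as enolate 5, which is O-silylated in the same flask so that the air-sensitive 2-aryl-coumaranone is never handled.

Step 3
Reactants: 6 tert-butyl{[4,6-dimethoxy-2-(4-methoxyphenyl)-1-benzofuran-3-yl]oxy}dimethylsilane; 7 bromoform
Product: 10 3-bromo-5,7-dimethoxy-2-(4-methoxyphenyl)-4H-chromen-4-one, via dibromocyclopropane 8 (not isolated), via silyloxyflavylium bromide 9 (not isolated)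
Conditions: CHBr3 (2 equiv), KOtBu (2.5 equiv), toluene, −30 °C → rt
Reagents that add atoms: none
Why: Dibromocarbene, formed from bromoform and KOtBu, should add [2+1] to the furan C2=C3 bond of 6 and give the cis-fused dibromocyclopropane 8. Pushed by the O1 lone pair and the silyloxy group, 8 should open by the disrotatory cyclopropyl-to-allyl-cation pathway with loss of the endo bromide, which breaks the former furan C2–C3 bond and gives the aromatic 3-bromo-4-silyloxyflavylium ion 9; bromide then removes the silyl group. The closest known reaction type is the Ciamician–Dennstedt-type dihalocarbene ring expansion, as used for cyclic silyl enol ethers (to 2-halo-enones) and for benzofurans (to chromenes). The six-membered pyranone is therefore not closed by a cyclisation but arises from the five-membered furan ring by one-carbon ring expansion through electrocyclic opening of the fused cyclopropane. No stereocentre is created, since racemic 8 is flattened again. The step needs chemoselective attack on C2=C3 over the three alkoxybenzene rings, which its enol-ether character secures, and the bromine must end at C3, which follows from the topology of the insertion.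

Step 4
Reactants: 2 5,7-bis(benzyloxy)-2-(4-methoxyphenyl)-4H-chromen-4-one; 10 3-bromo-5,7-dimethoxy-2-(4-methoxyphenyl)-4H-chromen-4-one
Product: 12 5,7-bis(benzyloxy)-5'',7''-dimethoxy-2,2''-bis(4-methoxyphenyl)-4H,4''H-[3,3''-bichromene]-4,4''-dione, via flavonylzinc chloride 11 (not isolated)
Conditions: 2 (1.3 equiv), LDA, THF, −78 °C; ZnCl2, −78 → 0 °C; then 10, Pd2(dba)3 (2.5 mol%), RuPhos (10 mol%), THF, 65 °C
Reagents that add atoms: none
Why: Carbonyl-assisted C3-lithiation of the flavone, immediate transmetalation to zinc (to suppress ring-opening of the 3-metallated chromone) and Negishi cross-coupling with a bulky dialkylbiarylphosphine–Pd catalyst should forge the tetra-ortho-substituted C3–C3'' bond.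

Step 5
Reactants: 12 5,7-bis(benzyloxy)-5'',7''-dimethoxy-2,2''-bis(4-methoxyphenyl)-4H,4''H-[3,3''-bichromene]-4,4''-dione
Product: 13 (2R,3R,2''R,3''R)-5,7-bis(benzyloxy)-5'',7''-dimethoxy-2,2''-bis(4-methoxyphenyl)-[3,3''-bichromane]-4,4''-dione
Conditions: H2 (60 bar), [Rh(cod)Cl]2 (2.5 mol%), chiral ferrocenyl bisphosphine–thiourea ligand (5.5 mol%), CH2Cl2–iPrOH, 60 °C
Reagents that add atoms: none
Why: Catalytic asymmetric hydrogenation of the chromone C2=C3 bond should deliver H2 syn to each tetrasubstituted enone, which gives 2,3-cis in both units, while the catalyst selects the same enantioface of both chromones and so gives the C2-symmetric (2R,3R,2''R,3''R) isomer, with rotation about the C3–C3'' axis at 60 °C expected to feed the matched atropisomer and the aryl ketones and benzyl ethers left untouched.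

Step 6
Reactants: 13 (2R,3R,2''R,3''R)-5,7-bis(benzyloxy)-5'',7''-dimethoxy-2,2''-bis(4-methoxyphenyl)-[3,3''-bichromane]-4,4''-dione
Product: 14 (2R,3R,2''R,3''R)-5,7,5''-trihydroxy-7''-methoxy-2,2''-bis(4-methoxyphenyl)-[3,3''-bichromane]-4,4''-dione
Conditions: BCl3 (6 equiv), pentamethylbenzene (6 equiv), CH2Cl2, −78 → 0 °C; MeOH quench
Reagents that add atoms: none
Why: Lewis-acid ether cleavage: BCl3 should remove both benzyl ethers at −78 °C (pentamethylbenzene traps the benzyl cation) and, through the C4''=O chelate, only the peri 5''-OMe on warming to 0 °C, leaving the 7''-, 4'- and 4'''-methyl ethers, and since no base is present the C3/C3'' centres should not be enolised.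

**Compound list**

1 | acacetin, 5,7-dihydroxy-2-(4-methoxyphenyl)-4H-chromen-4-one | COc1ccc(-c2cc(=O)c3c(O)cc(O)cc3o2)cc1 | starting material
2 | 5,7-bis(benzyloxy)-2-(4-methoxyphenyl)-4H-chromen-4-one | COc1ccc(-c2cc(=O)c3c(OCc4ccccc4)cc(OCc4ccccc4)cc3o2)cc1 | intermediate
3 | 4,6-dimethoxybenzofuran-3(2H)-one | COc1cc(OC)c2c(c1)OCC2=O | starting material
4 | 4-bromoanisole | COc1ccc(Br)cc1 | starting material
5 | sodium 4,6-dimethoxy-2-(4-methoxyphenyl)-1-benzofuran-3-olate | [Na+].[O-]c1c(-c2ccc(OC)cc2)oc2cc(OC)cc(OC)c12 | intermediate (not isolated)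
6 | tert-butyl{[4,6-dimethoxy-2-(4-methoxyphenyl)-1-benzofuran-3-yl]oxy}dimethylsilane | COc1ccc(-c2oc3cc(OC)cc(OC)c3c2O[Si](C)(C)C(C)(C)C)cc1 | intermediate
7 | bromoform | BrC(Br)Br | starting material
8 | 1,1-dibromo-6b-[(tert-butyldimethylsilyl)oxy]-4,6-dimethoxy-1a-(4-methoxyphenyl)-1a,6b-dihydro-1H-cyclopropa[b][1]benzofuran (racemic, cis-fused) | COc1ccc(cc1)C12Oc3cc(OC)cc(OC)c3C1(O[Si](C)(C)C(C)(C)C)C2(Br)Br | intermediate (not isolated)
9 | 3-bromo-4-[(tert-butyldimethylsilyl)oxy]-5,7-dimethoxy-2-(4-methoxyphenyl)chromenylium bromide | COc1ccc(cc1)-c1[o+]c2cc(OC)cc(OC)c2c(O[Si](C)(C)C(C)(C)C)c1Br.[Br-] | intermediate (not isolated)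
10 | 3-bromo-5,7-dimethoxy-2-(4-methoxyphenyl)-4H-chromen-4-one | COc1ccc(-c2oc3cc(OC)cc(OC)c3c(=O)c2Br)cc1 | intermediate
11 | [5,7-bis(benzyloxy)-2-(4-methoxyphenyl)-4-oxo-4H-chromen-3-yl]zinc chloride | COc1ccc(-c2oc3cc(OCc4ccccc4)cc(OCc4ccccc4)c3c(=O)c2[Zn]Cl)cc1 | intermediate (not isolated)
12 | 5,7-bis(benzyloxy)-5'',7''-dimethoxy-2,2''-bis(4-methoxyphenyl)-4H,4''H-[3,3''-bichromene]-4,4''-dione (racemic about the C3–C3'' axis) | COc1ccc(cc1)-c1oc2cc(OCc3ccccc3)cc(OCc3ccccc3)c2c(=O)c1-c1c(-c2ccc(OC)cc2)oc2cc(OC)cc(OC)c2c1=O | intermediate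
13 | (2R,3R,2''R,3''R)-5,7-bis(benzyloxy)-5'',7''-dimethoxy-2,2''-bis(4-methoxyphenyl)-[3,3''-bichromane]-4,4''-dione | COc1ccc([C@@H]2Oc3cc(OCc4ccccc4)cc(OCc4ccccc4)c3C(=O)[C@@H]2[C@H]2C(=O)c3c(OC)cc(OC)cc3O[C@H]2c2ccc(OC)cc2)cc1 | intermediate
14 | (2R,3R,2''R,3''R)-5,7,5''-trihydroxy-7''-methoxy-2,2''-bis(4-methoxyphenyl)-[3,3''-bichromane]-4,4''-dione | COc1ccc([C@@H]2Oc3cc(O)cc(O)c3C(=O)[C@@H]2[C@H]2C(=O)c3c(O)cc(OC)cc3O[C@H]2c2ccc(OC)cc2)cc1 | target

**Step count.** Total: 6 steps. Longest linear sequence: 5 steps (steps 2, 3, 4, 5, 6, from 3 and 4).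

**Steps most likely to fail**

1. Step 5. The two tetrasubstituted enones shield each other and may resist hydrogenation. Hydrogen delivery may also follow the axial chirality of each atropisomer of 12 instead of the catalyst, which would erode the enantiomeric excess.
Fallback, setting out from 2 and 10 and returning at 13: the C2 stereocentres are set on the unhindered monomers and the halves are joined afterwards. Flavone 2 is hydrogenated with the catalyst of step 5 to (2R)-5,7-bis(benzyloxy)-2-(4-methoxyphenyl)chroman-4-one F1. Bromide 10 is reduced with Zn in AcOH to 5,7-dimethoxy-2-(4-methoxyphenyl)-4H-chromen-4-one F2, which is hydrogenated likewise to (2R)-5,7-dimethoxy-2-(4-methoxyphenyl)chroman-4-one F3. Soft enolisation with iPr2Si(OTf)2 and Et3N, first of F1 and then of F3, gives the mixed diisopropylsilyl bis(enol ether) F4. Oxidation with CAN and NaHCO3 in MeCN at −20 °C couples the two tethered enol ethers to the 3,3''-linked diketone F5, with C2 and C2'' fixed and C3 and C3'' as formed. Double enolisation (LiHMDS, THF, −78 °C) and quenching with a hindered phenol as kinetic proton source should deliver each proton anti to the pseudo-axial C2 aryl group and give 13.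

2. Step 4. Transmetalation and reductive elimination at the tetra-ortho-substituted junction may be slow, so that protodezincation, ring-opening of the metallated chromone or homocoupling takes over.
Fallback, setting out from 10 and returning at 12: the pyranone of unit A is built last. Pd/XPhos α-arylation of the dianion of commercial 1-[2,4-bis(benzyloxy)-6-hydroxyphenyl]ethanone (NaOtBu, 2.2 equiv) with vinyl bromide 10 gives 1-[2,4-bis(benzyloxy)-6-hydroxyphenyl]-2-[5,7-dimethoxy-2-(4-methoxyphenyl)-4-oxo-4H-chromen-3-yl]ethanone F6. Allan–Robinson aroylation and cyclodehydration (4-methoxybenzoic anhydride, sodium 4-methoxybenzoate, 170 °C) then closes the chromone and gives 12.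

3. Step 6. Lewis-acid-promoted enolisation at C3/C3'' or reversible opening of the C2–O1 bond during the slower demethylation would erode the cis configuration, and benzyl transfer to the electron-rich rings is a second pathway.
Fallback, setting out from 10 and returning at 14: all three phenols are carried as benzyl ethers so that the last step is neutral. BCl3 (CH2Cl2, 0 °C) cleaves only the chelated 5-OMe of 10 and gives 3-bromo-5-hydroxy-7-methoxy-2-(4-methoxyphenyl)-4H-chromen-4-one F7. Benzylation (BnBr, K2CO3, DMF) gives 5-(benzyloxy)-3-bromo-7-methoxy-2-(4-methoxyphenyl)-4H-chromen-4-one F8. Negishi coupling with zinc reagent 11 as in step 4 gives 5,7,5''-tris(benzyloxy)-7''-methoxy-2,2''-bis(4-methoxyphenyl)-4H,4''H-[3,3''-bichromene]-4,4''-dione F9. Hydrogenation as in step 5 gives (2R,3R,2''R,3''R)-5,7,5''-tris(benzyloxy)-7''-methoxy-2,2''-bis(4-methoxyphenyl)-[3,3''-bichromane]-4,4''-dione F10. Hydrogenolysis (H2, 1 atm, Pd(OH)2/C, EtOAc–MeOH, rt) then gives 14.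

Further compounds
F1 | step 5 | (2R)-5,7-bis(benzyloxy)-2-(4-methoxyphenyl)chroman-4-one | O=C1C[C@H](c2ccc(OC)cc2)Oc2cc(OCc3ccccc3)cc(OCc3ccccc3)c12
F2 | step 5 | 5,7-dimethoxy-2-(4-methoxyphenyl)-4H-chromen-4-one | COc1ccc(-c2cc(=O)c3c(OC)cc(OC)cc3o2)cc1
F3 | step 5 | (2R)-5,7-dimethoxy-2-(4-methoxyphenyl)chroman-4-one | O=C1C[C@H](c2ccc(OC)cc2)Oc2cc(OC)cc(OC)c12
F4 | step 5 | {[(2R)-5,7-bis(benzyloxy)-2-(4-methoxyphenyl)-2H-chromen-4-yl]oxy}{[(2R)-5,7-dimethoxy-2-(4-methoxyphenyl)-2H-chromen-4-yl]oxy}diisopropylsilane | CC(C)[Si](C(C)C)(OC1=C[C@H](c2ccc(OC)cc2)Oc2cc(OCc3ccccc3)cc(OCc3ccccc3)c12)OC1=C[C@H](c2ccc(OC)cc2)Oc2cc(OC)cc(OC)c12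
F5 | step 5 | (2R,2''R)-5,7-bis(benzyloxy)-5'',7''-dimethoxy-2,2''-bis(4-methoxyphenyl)-[3,3''-bichromane]-4,4''-dione (mixture at C3 and C3'') | COc1ccc([C@@H]2Oc3cc(OCc4ccccc4)cc(OCc4ccccc4)c3C(=O)C2C2C(=O)c3c(OC)cc(OC)cc3O[C@H]2c2ccc(OC)cc2)cc1
F6 | step 4 | 1-[2,4-bis(benzyloxy)-6-hydroxyphenyl]-2-[5,7-dimethoxy-2-(4-methoxyphenyl)-4-oxo-4H-chromen-3-yl]ethanone | COc1ccc(-c2oc3cc(OC)cc(OC)c3c(=O)c2CC(=O)c2c(O)cc(OCc3ccccc3)cc2OCc2ccccc2)cc1
F7 | step 6 | 3-bromo-5-hydroxy-7-methoxy-2-(4-methoxyphenyl)-4H-chromen-4-one | COc1ccc(-c2oc3cc(OC)cc(O)c3c(=O)c2Br)cc1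
F8 | step 6 | 5-(benzyloxy)-3-bromo-7-methoxy-2-(4-methoxyphenyl)-4H-chromen-4-one | COc1ccc(-c2oc3cc(OC)cc(OCc4ccccc4)c3c(=O)c2Br)cc1
F9 | step 6 | 5,7,5''-tris(benzyloxy)-7''-methoxy-2,2''-bis(4-methoxyphenyl)-4H,4''H-[3,3''-bichromene]-4,4''-dione | COc1ccc(cc1)-c1oc2cc(OCc3ccccc3)cc(OCc3ccccc3)c2c(=O)c1-c1c(-c2ccc(OC)cc2)oc2cc(OC)cc(OCc3ccccc3)c2c1=O
F10 | step 6 | (2R,3R,2''R,3''R)-5,7,5''-tris(benzyloxy)-7''-methoxy-2,2''-bis(4-methoxyphenyl)-[3,3''-bichromane]-4,4''-dione | COc1ccc([C@@H]2Oc3cc(OCc4ccccc4)cc(OCc4ccccc4)c3C(=O)[C@@H]2[C@H]2C(=O)c3c(OCc4ccccc4)cc(OC)cc3O[C@H]2c2ccc(OC)cc2)cc1
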